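Ring C is cut at C3–C4 and at O1–C8a. This exposes an O1–C2–C3 unit that is the enolate of a ring-B aryl methyl ketone (a C,O-bis-nucleophile) and a C4–C4a–C8a unit that is a ring-A 2-bromobenzyl bromide (a 1,3-bis-electrophile). In one flask the enolate carbon is benzylated (C3–C4) and the enolate oxygen is then arylated under copper catalysis (O1–C8a), closing ring C as a flav-2-ene. The C2=C3 enol ether so formed is the handle for a reagent-controlled syn hydroboration that sets the 2,3-trans (2S,3R) centres. The O5/O7 pattern is differentiated at the salicylaldehyde stage of the ring-A fragment.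

Key step: step 7

Remark: the target is read as (2S,3R), that is 2,3-trans, the 7-O-galloyl ester of (−)-gallocatechin. IpcBH2 (monoisopinocampheylborane) is taken as a THF stock solution prepared beforehand from (−)-α-pinene.

Step 1
Reactants: 1 5-bromoresorcinol
Product: 3 2-bromo-4,6-dihydroxybenzaldehyde, via iminium chloride 2 (not isolated)
Conditions: POCl3, DMF, MeCN, 0 °C → rt; then H2O, 50 °C
Reagents that add atoms: N,N-dimethylformamide CN(C)C=O; water O
Why: Vilsmeier–Haack formylation; the chloroiminium ion should attack C4 of the resorcinol (para to one hydroxyl, ortho to the other, as with resorcinol and orcinol) rather than the doubly flanked C2, and hydrolysis of the iminium salt should give the aldehyde.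

Step 2
Reactants: 3 2-bromo-4,6-dihydroxybenzaldehyde
Product: 4 2-bromo-6-hydroxy-4-(methoxymethoxy)benzaldehyde
Conditions: MOMCl (1.05 equiv), i-Pr2NEt, CH2Cl2, 0 °C
Reagents that add atoms: chloromethyl methyl ether COCCl
Why: Williamson-type O-alkylation; the 6-OH is held in a hydrogen bond to the formyl group, so the free and more acidic 4-OH (para to the formyl group, the later O7) should react selectively.

Step 3
Reactants: 4 2-bromo-6-hydroxy-4-(methoxymethoxy)benzaldehyde
Product: 5 2-(benzyloxy)-6-bromo-4-(methoxymethoxy)benzaldehyde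
Conditions: BnBr, K2CO3, DMF, 50 °C
Reagents that add atoms: benzyl bromide BrCc1ccccc1
Why: Williamson etherification of the remaining chelated phenol (the later O5) under forcing carbonate conditions.

Step 4
Reactants: 5 2-(benzyloxy)-6-bromo-4-(methoxymethoxy)benzaldehyde
Product: 6 [2-(benzyloxy)-6-bromo-4-(methoxymethoxy)phenyl]methanol
Conditions: NaBH4, MeOH–THF, 0 °C
Reagents that add atoms: none
Why: borohydride reduction of an aromatic aldehyde; the aryl bromide, acetal and benzyl ether are inert.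

Step 5
Reactants: 6 [2-(benzyloxy)-6-bromo-4-(methoxymethoxy)phenyl]methanol
Product: 7 1-(benzyloxy)-3-bromo-2-(bromomethyl)-5-(methoxymethoxy)benzene
Conditions: CBr4, PPh3, CH2Cl2, 0 °C; filtered through a short plug and used at once
Reagents that add atoms: carbon tetrabromide BrC(Br)(Br)Br
Why: Appel reaction; the neutral conditions should spare the MOM acetal, and the electron-rich benzylic bromide is not stored.

Step 6
Reactants: 8 1-(3,4,5-trihydroxyphenyl)ethanone
Product: 9 1-[3,4,5-tris(benzyloxy)phenyl]ethanone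
Conditions: BnBr (3.5 equiv), K2CO3, DMF, 60 °C
Reagents that add atoms: benzyl bromide BrCc1ccccc1
Why: threefold Williamson etherification of the phenols; the ketone is not enolised by carbonate to a useful extent.

Step 7
Reactants: 7 1-(benzyloxy)-3-bromo-2-(bromomethyl)-5-(methoxymethoxy)benzene; 9 1-[3,4,5-tris(benzyloxy)phenyl]ethanone
Product: 11 5-(benzyloxy)-7-(methoxymethoxy)-2-[3,4,5-tris(benzyloxy)phenyl]-4H-chromene, via bromo ketone 10 (not isolated)
Conditions: 9 (1.3 equiv), LiN(SiMe3)2, THF, −78 °C; 7, −78 → 0 °C; then CuI (10 mol %), 1,10-phenanthroline (20 mol %), Cs2CO3, DMF, 110 °C (THF distilled off), under argon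
Reagents that add atoms: none
Why: The lithium enolate of 9 should displace the benzylic bromide of 7 by SN2 attack through carbon (C3–C4), giving ketone 10, whose only enolisable position is C3; Cs2CO3 then regenerates the Z-enolate, and its oxygen is joined to C8a by an Ullmann-type copper cycle (oxidative addition of the aryl C–Br bond, C–O reductive elimination), which forms O1–C8a. The closest known reactions are the copper-catalysed domino C-benzylation/O-arylation of 1,3-dicarbonyl compounds with 2-halobenzyl halides to 4H-chromenes and the copper-catalysed enolate O-arylation of 2-haloaryl ketones to benzofurans. Ring C closes as a six-membered ring by intramolecular attack of the enolate oxygen on the metal-bound aryl carbon (6-exo with respect to the breaking C–Br bond); the alternative C-arylation would need a benzocyclobutene and is therefore not expected. No stereocentre is formed; the step fixes the C2=C3 enol ether that carries the later stereocontrol. The selectivity needed is mono- over di-benzylation and C- over O-alkylation, secured by the lithium counter-ion at low temperature, the excess of 9 and the doubly ortho-substituted electrophile, together with chemoselection between the two C–Br bonds, secured because the benzylic bromide reacts without metal at −78 to 0 °C whereas the aryl bromide reacts only with copper at 110 °C. Air is excluded because the electron-rich flav-2-ene 11 is prone to oxidation toward the flavylium ion.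

Step 8
Reactants: 11 5-(benzyloxy)-7-(methoxymethoxy)-2-[3,4,5-tris(benzyloxy)phenyl]-4H-chromene
Product: 13 (2S,3R)-5-(benzyloxy)-7-(methoxymethoxy)-2-[3,4,5-tris(benzyloxy)phenyl]chroman-3-ol, via C3-isopinocampheylborane 12 (not isolated)
Conditions: IpcBH2 [from (−)-α-pinene, 1.2 equiv], THF, −25 °C; then NaOH, H2O2, 0 °C → rt
Reagents that add atoms: hydrogen peroxide OO
Why: asymmetric hydroboration–oxidation; boron should add to C3 (the β-carbon of the enol ether and the less substituted styrenic carbon) and hydrogen to C2 on the same face, so oxidation with retention gives the 2,3-trans alcohol, while the face, and with it C2 as S and C3 as R, is chosen by the chiral borane, the (−)-α-pinene-derived reagent being selected by analogy with its known sense of addition to 1-arylcycloalkenes.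

Step 9
Reactants: 13 (2S,3R)-5-(benzyloxy)-7-(methoxymethoxy)-2-[3,4,5-tris(benzyloxy)phenyl]chroman-3-ol
Product: 14 (2S,3R)-5-(benzyloxy)-2-[3,4,5-tris(benzyloxy)phenyl]chroman-3,7-diol
Conditions: aq. HCl (cat.), MeOH–THF, 45 °C
Reagents that add atoms: none
Why: acid-catalysed acetal exchange should remove the MOM group as dimethoxymethane, while the benzyl ethers and the thermodynamically preferred trans-flavan persist.

Step 10
Reactants: 15 3,4,5-tris(benzyloxy)benzoic acid
Product: 16 3,4,5-tris(benzyloxy)benzoyl chloride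
Conditions: (COCl)2, DMF (cat.), CH2Cl2, rt; evaporated and used crude
Reagents that add atoms: oxalyl chloride ClC(=O)C(Cl)=O
Why: standard acid chloride formation through the Vilsmeier-type chloroiminium catalyst.

Step 11
Reactants: 14 (2S,3R)-5-(benzyloxy)-2-[3,4,5-tris(benzyloxy)phenyl]chroman-3,7-diol; 16 3,4,5-tris(benzyloxy)benzoyl chloride
Product: 17 (2S,3R)-5-(benzyloxy)-3-hydroxy-2-[3,4,5-tris(benzyloxy)phenyl]chroman-7-yl 3,4,5-tris(benzyloxy)benzoate
Conditions: 16 (1.05 equiv), Et3N, CH2Cl2, −20 → 0 °C, no acyl-transfer catalyst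
Reagents that add atoms: none
Why: chemoselective O-acylation; the phenol at C7 is deprotonated by the amine and should be acylated much faster than the neutral, hindered secondary 3-OH in the absence of a nucleophilic catalyst.

Step 12
Reactants: 17 (2S,3R)-5-(benzyloxy)-3-hydroxy-2-[3,4,5-tris(benzyloxy)phenyl]chroman-7-yl 3,4,5-tris(benzyloxy)benzoate
Product: 18 (2S,3R)-3,5-dihydroxy-2-(3,4,5-trihydroxyphenyl)chroman-7-yl 3,4,5-trihydroxybenzoate
Conditions: H2 (1 atm), Pd(OH)2/C, THF–MeOH, rt
Reagents that add atoms: none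
Why: hydrogenolysis of the seven O-benzyl groups under neutral conditions, which should leave the aryl ester, the C2–O1 bond and both stereocentres untouched.

Compound list
1 | 5-bromoresorcinol (5-bromobenzene-1,3-diol) | Oc1cc(O)cc(Br)c1 | starting material
2 | N-[(2-bromo-4,6-dihydroxyphenyl)methylidene]-N-methylmethanaminium chloride | C[N+](C)=Cc1c(Br)cc(O)cc1O.[Cl-] | intermediate
3 | 2-bromo-4,6-dihydroxybenzaldehyde | O=Cc1c(Br)cc(O)cc1O | intermediate
4 | 2-bromo-6-hydroxy-4-(methoxymethoxy)benzaldehyde | O=Cc1c(Br)cc(OCOC)cc1O | intermediate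
5 | 2-(benzyloxy)-6-bromo-4-(methoxymethoxy)benzaldehyde | O=Cc1c(Br)cc(OCOC)cc1OCc1ccccc1 | intermediate
6 | [2-(benzyloxy)-6-bromo-4-(methoxymethoxy)phenyl]methanol | OCc1c(Br)cc(OCOC)cc1OCc1ccccc1 | intermediate
7 | 1-(benzyloxy)-3-bromo-2-(bromomethyl)-5-(methoxymethoxy)benzene | BrCc1c(Br)cc(OCOC)cc1OCc1ccccc1 | intermediate
8 | 1-(3,4,5-trihydroxyphenyl)ethanone | CC(=O)c1cc(O)c(O)c(O)c1 | starting material
9 | 1-[3,4,5-tris(benzyloxy)phenyl]ethanone | CC(=O)c1cc(OCc2ccccc2)c(OCc2ccccc2)c(OCc2ccccc2)c1 | intermediate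
10 | 3-[2-(benzyloxy)-6-bromo-4-(methoxymethoxy)phenyl]-1-[3,4,5-tris(benzyloxy)phenyl]propan-1-one | O=C(CCc1c(Br)cc(OCOC)cc1OCc1ccccc1)c1cc(OCc2ccccc2)c(OCc2ccccc2)c(OCc2ccccc2)c1 | intermediate
11 | 5-(benzyloxy)-7-(methoxymethoxy)-2-[3,4,5-tris(benzyloxy)phenyl]-4H-chromene | COCOc1cc(OCc2ccccc2)c2c(c1)OC(c1cc(OCc3ccccc3)c(OCc3ccccc3)c(OCc3ccccc3)c1)=CC2 | intermediate
12 | [2,3-trans-5-(benzyloxy)-7-(methoxymethoxy)-2-[3,4,5-tris(benzyloxy)phenyl]chroman-3-yl](isopinocampheyl)borane, same spatial arrangement at C2 and C3 as in 13, isopinocampheyl group from (−)-α-pinene | C[C@@H]1[C@@H](B[C@@H]3Cc4c(OCc5ccccc5)cc(OCOC)cc4O[C@H]3c6cc(OCc7ccccc7)c(OCc7ccccc7)c(OCc7ccccc7)c6)C[C@H]2C[C@@H]1C2(C)C | intermediate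
13 | (2S,3R)-5-(benzyloxy)-7-(methoxymethoxy)-2-[3,4,5-tris(benzyloxy)phenyl]chroman-3-ol | COCOc1cc(OCc2ccccc2)c2c(c1)O[C@@H](c1cc(OCc3ccccc3)c(OCc3ccccc3)c(OCc3ccccc3)c1)[C@H](O)C2 | intermediate
14 | (2S,3R)-5-(benzyloxy)-2-[3,4,5-tris(benzyloxy)phenyl]chroman-3,7-diol | Oc1cc(OCc2ccccc2)c2c(c1)O[C@@H](c1cc(OCc3ccccc3)c(OCc3ccccc3)c(OCc3ccccc3)c1)[C@H](O)C2 | intermediate
15 | 3,4,5-tris(benzyloxy)benzoic acid | OC(=O)c1cc(OCc2ccccc2)c(OCc2ccccc2)c(OCc2ccccc2)c1 | starting material
16 | 3,4,5-tris(benzyloxy)benzoyl chloride | ClC(=O)c1cc(OCc2ccccc2)c(OCc2ccccc2)c(OCc2ccccc2)c1 | intermediate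
17 | (2S,3R)-5-(benzyloxy)-3-hydroxy-2-[3,4,5-tris(benzyloxy)phenyl]chroman-7-yl 3,4,5-tris(benzyloxy)benzoate | O=C(Oc1cc(OCc2ccccc2)c2c(c1)O[C@@H](c1cc(OCc3ccccc3)c(OCc3ccccc3)c(OCc3ccccc3)c1)[C@H](O)C2)c1cc(OCc2ccccc2)c(OCc2ccccc2)c(OCc2ccccc2)c1 | intermediate
18 | (2S,3R)-3,5-dihydroxy-2-(3,4,5-trihydroxyphenyl)chroman-7-yl 3,4,5-trihydroxybenzoate | O=C(Oc1cc(O)c2c(c1)O[C@@H](c1cc(O)c(O)c(O)c1)[C@H](O)C2)c1cc(O)c(O)c(O)c1 | target

Total step count: 12. Longest linear sequence: 10 steps (steps 1, 2, 3, 4, 5, 7, 8, 9, 11, 12).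

Steps most likely to fail

1. Step 7. The enolate may be benzylated twice or at oxygen. In the copper stage, slow oxidative addition of the electron-rich aryl bromide may give way to protodebromination or aldol self-condensation, and the flav-2-ene may be oxidised by adventitious air. The fallback sets out from aldehyde 5 and ketone 9 and builds the C3–C4 bond by condensation instead of alkylation. Claisen–Schmidt condensation (KOH, EtOH–THF, rt) should give the chalcone (E)-3-[2-(benzyloxy)-6-bromo-4-(methoxymethoxy)phenyl]-1-[3,4,5-tris(benzyloxy)phenyl]prop-2-en-1-one F1. Conjugate reduction with [(Ph3P)CuH]6 (cat.) and PhSiH3 in toluene should then give the bromo ketone 10, now isolated and purified. Ring closure is changed to palladium-catalysed enolate O-arylation (Pd2(dba)3, DPEphos, Cs2CO3, toluene, 100 °C), and the fallback comes back to the route at 11.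

2. Step 8. The bulky chiral borane may add sluggishly or with low enantiofacial selectivity to the enol ether. The fallback sets out from 11 and replaces asymmetric induction by resolution. BH3·SMe2 in THF at 0 °C followed by NaOH/H2O2 should give racemic trans-5-(benzyloxy)-7-(methoxymethoxy)-2-[3,4,5-tris(benzyloxy)phenyl]chroman-3-ol F2. Esterification with (S)-2-methoxy-2-phenylacetic acid (DCC, DMAP, CH2Cl2) should give two diastereomers, separated by chromatography or crystallisation: the wanted (2S,3R)-chroman-3-yl (S)-2-methoxy-2-phenylacetate F3 and the unwanted (2R,3S)-chroman-3-yl (S)-2-methoxy-2-phenylacetate F4. Methanolysis of F3 (K2CO3, MeOH–THF) comes back to the route at 13.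

3. Step 11. Chemoselectivity may be lost, with acylation of the secondary 3-OH or double acylation. The fallback sets out from 13 and masks the 3-OH first. NaH and BnBr in DMF should give (2S,3R)-3,5-bis(benzyloxy)-7-(methoxymethoxy)-2-[3,4,5-tris(benzyloxy)phenyl]chroman F5. Aqueous HCl in MeOH–THF should then give (2S,3R)-3,5-bis(benzyloxy)-2-[3,4,5-tris(benzyloxy)phenyl]chroman-7-ol F6. Steglich esterification with acid 15 (EDC·HCl, DMAP, CH2Cl2) should give (2S,3R)-3,5-bis(benzyloxy)-2-[3,4,5-tris(benzyloxy)phenyl]chroman-7-yl 3,4,5-tris(benzyloxy)benzoate F7. Hydrogenolysis (H2, Pd(OH)2/C, THF–MeOH) comes back to the route at 18.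

Further compounds
F1 | step 7 | (E)-3-[2-(benzyloxy)-6-bromo-4-(methoxymethoxy)phenyl]-1-[3,4,5-tris(benzyloxy)phenyl]prop-2-en-1-one | O=C(/C=C/c1c(Br)cc(OCOC)cc1OCc1ccccc1)c1cc(OCc2ccccc2)c(OCc2ccccc2)c(OCc2ccccc2)c1
F2 | step 8 | racemic trans-5-(benzyloxy)-7-(methoxymethoxy)-2-[3,4,5-tris(benzyloxy)phenyl]chroman-3-ol | COCOc1cc(OCc2ccccc2)c2c(c1)O[C@@H](c1cc(OCc3ccccc3)c(OCc3ccccc3)c(OCc3ccccc3)c1)[C@H](O)C2.COCOc1cc(OCc2ccccc2)c2c(c1)O[C@H](c1cc(OCc3ccccc3)c(OCc3ccccc3)c(OCc3ccccc3)c1)[C@@H](O)C2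
F3 | step 8 | (2S,3R)-5-(benzyloxy)-7-(methoxymethoxy)-2-[3,4,5-tris(benzyloxy)phenyl]chroman-3-yl (S)-2-methoxy-2-phenylacetate | COCOc1cc(OCc2ccccc2)c2c(c1)O[C@@H](c1cc(OCc3ccccc3)c(OCc3ccccc3)c(OCc3ccccc3)c1)[C@H](OC(=O)[C@@H](OC)c1ccccc1)C2
F4 | step 8 | (2R,3S)-5-(benzyloxy)-7-(methoxymethoxy)-2-[3,4,5-tris(benzyloxy)phenyl]chroman-3-yl (S)-2-methoxy-2-phenylacetate | COCOc1cc(OCc2ccccc2)c2c(c1)O[C@H](c1cc(OCc3ccccc3)c(OCc3ccccc3)c(OCc3ccccc3)c1)[C@@H](OC(=O)[C@@H](OC)c1ccccc1)C2
F5 | step 11 | (2S,3R)-3,5-bis(benzyloxy)-7-(methoxymethoxy)-2-[3,4,5-tris(benzyloxy)phenyl]chroman | COCOc1cc(OCc2ccccc2)c2c(c1)O[C@@H](c1cc(OCc3ccccc3)c(OCc3ccccc3)c(OCc3ccccc3)c1)[C@H](OCc1ccccc1)C2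
F6 | step 11 | (2S,3R)-3,5-bis(benzyloxy)-2-[3,4,5-tris(benzyloxy)phenyl]chroman-7-ol | Oc1cc(OCc2ccccc2)c2c(c1)O[C@@H](c1cc(OCc3ccccc3)c(OCc3ccccc3)c(OCc3ccccc3)c1)[C@H](OCc1ccccc1)C2
F7 | step 11 | (2S,3R)-3,5-bis(benzyloxy)-2-[3,4,5-tris(benzyloxy)phenyl]chroman-7-yl 3,4,5-tris(benzyloxy)benzoate | O=C(Oc1cc(OCc2ccccc2)c2c(c1)O[C@@H](c1cc(OCc3ccccc3)c(OCc3ccccc3)c(OCc3ccccc3)c1)[C@H](OCc1ccccc1)C2)c1cc(OCc2ccccc2)c(OCc2ccccc2)c(OCc2ccccc2)c1
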